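The route rests on opening the pyran ring of the chromene at C4–C4a and O1–C2, which leads back to an aryl 1,1-dimethylpropargyl ether. On the benzene ring, C8a (bearing O1) lies para to C6 (bearing the CH2 link to the pyranone ring), so this ether has a mirror plane and two identical ortho carbons. Heating sets off a [3,3] shift, a hydrogen shift and an oxa-6π closure that build the pyran ring in one operation. The precursor carries TBS ethers on both phenols next to the benzylic carbon, because a free one would flank the allenyl group and could close the ring the wrong way. C8 is acylated last.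

Key step: step 6

Assumption: the side-chain stereocentre of the target is read as (S) and is bought in with the chiral acid; all other starting materials are achiral catalogue compounds.

Step 1
Reactants: 1 2,4,6-trihydroxybenzaldehyde; 2 3-chloro-3-methylbut-1-yne
Product: 3 2,6-dihydroxy-4-[(2-methylbut-3-yn-2-yl)oxy]benzaldehyde
Conditions: DBU (1.1 equiv), CuCl2·2H2O (1 mol%), MeCN, −5 → 0 °C, Ar
Reagents that add atoms: none
Why: Copper-catalysed propargylic substitution by a phenoxide is the standard way to tertiary aryl propargyl ethers, and with about one equivalent of base the bulky electrophile should go to the 4-oxygen, which belongs to the most acidic phenol (para to the formyl group and not hydrogen-bonded to it) and is the least hindered of the three.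

Step 2
Reactants: 3 2,6-dihydroxy-4-[(2-methylbut-3-yn-2-yl)oxy]benzaldehyde
Product: 4 2,6-bis[(tert-butyldimethylsilyl)oxy]-4-[(2-methylbut-3-yn-2-yl)oxy]benzaldehyde
Conditions: TBSCl (2.6 equiv), imidazole (5 equiv), DMF, 0 °C → rt
Reagents that add atoms: tert-butyldimethylsilyl chloride (TBSCl), CC(C)(C)[Si](C)(C)Cl
Why: Imidazole-promoted silylation of phenols with excess reagent in DMF overcomes the hydrogen bond to the formyl oxygen, keeps the mirror symmetry, and removes the two salicylaldehyde-type O–H groups that would otherwise attack the pyranone lactone in step 5 and compete for ring closure in step 6.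

Step 3
Reactants: 5 pentan-3-one
Product: 6 trimethyl(pent-2-en-3-yloxy)silane (E/Z mixture)
Conditions: TMSOTf (1.1 equiv), Et3N (1.3 equiv), CH2Cl2, 0 °C; pentane extraction, distillation
Reagents that add atoms: trimethylsilyl trifluoromethanesulfonate (TMSOTf), C[Si](C)(C)OS(=O)(=O)C(F)(F)F
Why: Soft enolisation of a symmetrical ketone with a silyl triflate and a tertiary amine gives the silyl enol ether without any regiochemical question, and the alkene geometry is irrelevant because that carbon becomes sp2 C5 of the pyranone.

Step 4
Reactants: 6 trimethyl(pent-2-en-3-yloxy)silane; 7 malonyl dichloride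
Product: 9 6-ethyl-4-hydroxy-5-methyl-2H-pyran-2-one, via 4-methyl-3,5-dioxoheptanoyl chloride 8 (not isolated)
Conditions: Et2O, −20 °C → rt
Reagents that add atoms: none
Why: This is the cyclocondensation of a silyl enol ether with malonyl dichloride, in which C-acylation at the enol carbon gives 8, the enol oxygen of its ethyl ketone closes on the second acid chloride (6-exo-trig lactonisation), and tautomerisation gives the 4-hydroxy-2-pyranone with methyl on C5 and ethyl on C6.

Step 5
Reactants: 4 2,6-bis[(tert-butyldimethylsilyl)oxy]-4-[(2-methylbut-3-yn-2-yl)oxy]benzaldehyde; 9 6-ethyl-4-hydroxy-5-methyl-2H-pyran-2-one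
Product: 11 3-({2,6-bis[(tert-butyldimethylsilyl)oxy]-4-[(2-methylbut-3-yn-2-yl)oxy]phenyl}methyl)-6-ethyl-4-hydroxy-5-methyl-2H-pyran-2-one, via arylidene pyrandione 10 (not isolated)
Conditions: Hantzsch ester (diethyl 2,6-dimethyl-1,4-dihydropyridine-3,5-dicarboxylate, 1.2 equiv), L-proline (20 mol%), CH2Cl2, rt
Reagents that add atoms: none
Why: This is the organocatalytic three-component reductive alkylation (Knoevenagel condensation through the proline iminium ion, then conjugate hydride transfer from the Hantzsch ester), which is established for 4-hydroxy-2-pyranones and aromatic aldehydes; fast reduction of 10 and its two ortho substituents suppress addition of a second pyranone, and neither the alkyne nor the silyl ethers react.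

Step 6
Reactants: 11 3-({2,6-bis[(tert-butyldimethylsilyl)oxy]-4-[(2-methylbut-3-yn-2-yl)oxy]phenyl}methyl)-6-ethyl-4-hydroxy-5-methyl-2H-pyran-2-one
Product: 15 3-({5,7-bis[(tert-butyldimethylsilyl)oxy]-2,2-dimethyl-2H-chromen-6-yl}methyl)-6-ethyl-4-hydroxy-5-methyl-2H-pyran-2-one, via allenyl cyclohexadienone 12 (not isolated), via ortho-allenylphenol 13 (not isolated), via vinyl ortho-quinone methide 14 (not isolated)
Conditions: o-xylene (degassed, dilute), 135 °C, Ar
Reagents that add atoms: none
Why: This is the thermal aromatic propargyl Claisen rearrangement of an aryl 1,1-dimethylpropargyl ether, the standard entry to 2,2-dimethyl-2H-chromenes: the [3,3] shift breaks the O–CMe2 bond and joins the alkyne terminus to an ortho carbon (C4–C4a) to give dienone 12, which enolises to allenylphenol 13. A 1,5-hydrogen shift from the new phenol O–H to the central allene carbon then gives the vinyl ortho-quinone methide 14. The pyran ring closes by a disrotatory oxa-6π electrocyclisation that joins the carbonyl oxygen to CMe2 (O1–C2) and restores the benzene ring. No stereocentre is formed. The site of the [3,3] shift needs no control, because the mirror plane through C6 and C8a makes the two ortho carbons equivalent, and the geminal methyl groups keep the required temperature moderate. The choice between the two oxygens that flank the allenyl group does need control and is secured by the silyl ether on the neighbouring oxygen, which has no O–H to shift, so only the former ether oxygen can become O1; the same silyl ethers block loss of the pyranone through a quinone methide at the benzylic carbon.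

Step 7
Reactants: 15 3-({5,7-bis[(tert-butyldimethylsilyl)oxy]-2,2-dimethyl-2H-chromen-6-yl}methyl)-6-ethyl-4-hydroxy-5-methyl-2H-pyran-2-one
Product: 16 3-[(5,7-dihydroxy-2,2-dimethyl-2H-chromen-6-yl)methyl]-6-ethyl-4-hydroxy-5-methyl-2H-pyran-2-one
Conditions: TBAF (2.2 equiv), AcOH (2.4 equiv), THF, 0 °C, Ar; used promptly
Reagents that add atoms: none
Why: Fluoride cleavage of aryl silyl ethers, buffered with acetic acid so that the air-sensitive phenoxides are protonated at once, avoids both the acid that would protonate the electron-rich C3=C4 alkene and the heat that would let the pyran ring open and re-close on the 5-oxygen.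

Step 8
Reactants: 17 (S)-2-methylbutanoic acid
Product: 18 (S)-2-methylbutanoyl chloride
Conditions: (COCl)2 (1.2 equiv), DMF (1 mol%), CH2Cl2, 0 °C → rt; used as a CH2Cl2 solution
Reagents that add atoms: oxalyl chloride, O=C(Cl)C(=O)Cl
Why: Acid chloride formation through the Vilsmeier-type chloroiminium catalyst runs without any base, so no ketene can form and the (S) centre is carried over unchanged.

Step 9
Reactants: 16 3-[(5,7-dihydroxy-2,2-dimethyl-2H-chromen-6-yl)methyl]-6-ethyl-4-hydroxy-5-methyl-2H-pyran-2-one; 18 (S)-2-methylbutanoyl chloride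
Product: 19 3-({5,7-dihydroxy-2,2-dimethyl-8-[(2S)-2-methylbutanoyl]-2H-chromen-6-yl}methyl)-6-ethyl-4-hydroxy-5-methyl-2H-pyran-2-one
Conditions: 18 (1.2 equiv), TiCl4 (3.5 equiv), 2,6-di-tert-butyl-4-methylpyridine (4.5 equiv), CH2Cl2, −78 → −30 °C; quench into ice-water
Reagents that add atoms: none
Why: In this Friedel–Crafts C-acylation of a phloroglucinol-type ring, C8 is the only unsubstituted arene carbon and is ortho or para to three oxygens, any aryl ester formed first can move there by a Fries shift on titanium, the hindered pyridine traps HCl before it can protonate the C3=C4 alkene yet is too weak a base to enolise the ketone, and the (S) centre therefore comes unchanged from 17.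

Compound list
1 | 2,4,6-trihydroxybenzaldehyde | O=Cc1c(O)cc(O)cc1O | starting material
2 | 3-chloro-3-methylbut-1-yne | CC(C)(Cl)C#C | starting material
3 | 2,6-dihydroxy-4-[(2-methylbut-3-yn-2-yl)oxy]benzaldehyde | O=Cc1c(O)cc(OC(C)(C)C#C)cc1O | intermediate
4 | 2,6-bis[(tert-butyldimethylsilyl)oxy]-4-[(2-methylbut-3-yn-2-yl)oxy]benzaldehyde | O=Cc1c(O[Si](C)(C)C(C)(C)C)cc(OC(C)(C)C#C)cc1O[Si](C)(C)C(C)(C)C | intermediate
5 | pentan-3-one | CCC(=O)CC | starting material
6 | trimethyl(pent-2-en-3-yloxy)silane (E/Z mixture) | CC=C(CC)O[Si](C)(C)C | intermediate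
7 | malonyl dichloride (propanedioyl dichloride) | O=C(Cl)CC(=O)Cl | starting material
8 | 4-methyl-3,5-dioxoheptanoyl chloride (racemic, not isolated) | CCC(=O)C(C)C(=O)CC(=O)Cl | intermediate
9 | 6-ethyl-4-hydroxy-5-methyl-2H-pyran-2-one | CCc1oc(=O)cc(O)c1C | intermediate
10 | 3-({2,6-bis[(tert-butyldimethylsilyl)oxy]-4-[(2-methylbut-3-yn-2-yl)oxy]phenyl}methylidene)-6-ethyl-5-methyl-2H-pyran-2,4(3H)-dione (not isolated) | CCC1=C(C)C(=O)C(=Cc2c(O[Si](C)(C)C(C)(C)C)cc(OC(C)(C)C#C)cc2O[Si](C)(C)C(C)(C)C)C(=O)O1 | intermediate
11 | 3-({2,6-bis[(tert-butyldimethylsilyl)oxy]-4-[(2-methylbut-3-yn-2-yl)oxy]phenyl}methyl)-6-ethyl-4-hydroxy-5-methyl-2H-pyran-2-one | CCc1oc(=O)c(Cc2c(O[Si](C)(C)C(C)(C)C)cc(OC(C)(C)C#C)cc2O[Si](C)(C)C(C)(C)C)c(O)c1C | intermediate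
12 | 3-({2,6-bis[(tert-butyldimethylsilyl)oxy]-3-(3-methylbuta-1,2-dien-1-yl)-4-oxocyclohexa-1,5-dien-1-yl}methyl)-6-ethyl-4-hydroxy-5-methyl-2H-pyran-2-one (racemic at the sp3 ring carbon, not isolated) | O=C1C=C(O[Si](C)(C)C(C)(C)C)C(Cc2c(O)c(C)c(CC)oc2=O)=C(O[Si](C)(C)C(C)(C)C)C1C=C=C(C)C | intermediate
13 | 3-({2,6-bis[(tert-butyldimethylsilyl)oxy]-4-hydroxy-3-(3-methylbuta-1,2-dien-1-yl)phenyl}methyl)-6-ethyl-4-hydroxy-5-methyl-2H-pyran-2-one (not isolated) | CCc1oc(=O)c(Cc2c(O[Si](C)(C)C(C)(C)C)cc(O)c(C=C=C(C)C)c2O[Si](C)(C)C(C)(C)C)c(O)c1C | intermediate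
14 | 3-({2,6-bis[(tert-butyldimethylsilyl)oxy]-3-(3-methylbut-2-en-1-ylidene)-4-oxocyclohexa-1,5-dien-1-yl}methyl)-6-ethyl-4-hydroxy-5-methyl-2H-pyran-2-one (not isolated) | O=C1C=C(O[Si](C)(C)C(C)(C)C)C(Cc2c(O)c(C)c(CC)oc2=O)=C(O[Si](C)(C)C(C)(C)C)C1=CC=C(C)C | intermediate
15 | 3-({5,7-bis[(tert-butyldimethylsilyl)oxy]-2,2-dimethyl-2H-chromen-6-yl}methyl)-6-ethyl-4-hydroxy-5-methyl-2H-pyran-2-one | CCc1oc(=O)c(Cc2c(O[Si](C)(C)C(C)(C)C)cc3OC(C)(C)C=Cc3c2O[Si](C)(C)C(C)(C)C)c(O)c1C | intermediate
16 | 3-[(5,7-dihydroxy-2,2-dimethyl-2H-chromen-6-yl)methyl]-6-ethyl-4-hydroxy-5-methyl-2H-pyran-2-one | CCc1oc(=O)c(Cc2c(O)cc3OC(C)(C)C=Cc3c2O)c(O)c1C | intermediate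
17 | (S)-2-methylbutanoic acid | CC[C@H](C)C(=O)O | starting material
18 | (S)-2-methylbutanoyl chloride | CC[C@H](C)C(=O)Cl | intermediate
19 | 3-({5,7-dihydroxy-2,2-dimethyl-8-[(2S)-2-methylbutanoyl]-2H-chromen-6-yl}methyl)-6-ethyl-4-hydroxy-5-methyl-2H-pyran-2-one | CCc1oc(=O)c(Cc2c(O)c3c(c(C(=O)[C@@H](C)CC)c2O)OC(C)(C)C=C3)c(O)c1C | target

Total step count: 9. Longest linear sequence: 6 steps (1, 2, 5, 6, 7, 9 from compound 1; the pyranone branch 3, 4, 5, 6, 7, 9 from compound 5 is equally long).

Steps most likely to fail

Step 6. A silyl group may be lost or may migrate at 135 °C under the influence of the acidic pyranone O–H before the ring has closed, which would re-open the choice between two oxygens. The tertiary propargylic C–O bond may ionise, and the quinone methide may oligomerise instead of closing. The fallback sets out from 11 and replaces the pericyclic cascade by a catalytic 6-endo-dig intramolecular hydroarylation with Ph3PAuNTf2 (2–5 mol%, CH2Cl2, rt). The alkyne bound to monovalent gold is attacked by the ortho carbon in an electrophilic aromatic substitution, and protodeauration follows. The O–CMe2 bond never breaks, so no allenylphenol arises and no choice of oxygen exists, while the symmetry still allows only one product. It comes back to the route at 15 and makes no new compound F0.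

Step 9. The electron-rich C3=C4 alkene may be protonated or activated by the Lewis acid, leading to addition of HCl or oligomerisation. The methylene bridge may be cut by acid, acylation may stop at oxygen, and soft enolisation of the titanium-bound ketone may erode the (S) centre. The fallback avoids acid altogether and sets out from 15 together with 18.
- NIS (MeCN, 0 °C, dark) should iodinate the only arene C–H to give the 8-iodochromene F1.
- Separately, 18 with MeNHOMe·HCl and pyridine (CH2Cl2, 0 °C) gives the Weinreb amide F2.
- F1 is treated with i-PrMgCl·LiCl (2.1 equiv, THF, −20 → 0 °C). The first equivalent only deprotonates the pyranone O–H and thereby shields the lactone as its magnesium salt. The second carries out iodine–magnesium exchange to give the arylmagnesium chloride F3.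
- F3 adds to F2, and the chelated adduct survives until work-up, so neither over-addition nor enolisation can touch the stereocentre. The product is the 8-acyl bis-silyl ether F4.
- TBAF/AcOH under the conditions of step 7 then brings the sequence back to the route at 19.

Step 5. Iminium formation may be slow at an aldehyde that is both hindered and strongly donor-substituted. A silyl group may be lost from the push–pull alkylidene, after which the freed phenol could attack the lactone. The alkylidene may also be captured by a second pyranone before hydride transfer. The fallback sets out from 4 and changes the bond formation from condensation and reduction to an ionisation-driven substitution. Reduction with i-Bu2AlH (CH2Cl2, −78 °C, where the aluminium alkoxide should not trigger oxygen-to-oxygen silyl migration) gives the benzylic alcohol F5. F5 is then stirred with an excess of 9 in (CF3)2CHOH at rt. Dehydrative Friedel–Crafts-type benzylation of 4-hydroxy-2-pyranones by ionisable benzylic alcohols is known. The trioxygenated benzylic cation forms without added acid, and any O-alkylation is reversible under these conditions, so the C3-benzyl product should accumulate. The fallback comes back to the route at 11.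

Further compounds
F0 | step 6 | none | none
F1 | step 9 | 3-({5,7-bis[(tert-butyldimethylsilyl)oxy]-8-iodo-2,2-dimethyl-2H-chromen-6-yl}methyl)-6-ethyl-4-hydroxy-5-methyl-2H-pyran-2-one | CCc1oc(=O)c(Cc2c(O[Si](C)(C)C(C)(C)C)c(I)c3OC(C)(C)C=Cc3c2O[Si](C)(C)C(C)(C)C)c(O)c1C
F2 | step 9 | (2S)-N-methoxy-N,2-dimethylbutanamide | CC[C@H](C)C(=O)N(C)OC
F3 | step 9 | 8-chloromagnesio derivative of 15 as its pyranone O-magnesium chloride salt | CCc1oc(=O)c(Cc2c(O[Si](C)(C)C(C)(C)C)c([Mg]Cl)c3OC(C)(C)C=Cc3c2O[Si](C)(C)C(C)(C)C)c(O[Mg]Cl)c1C
F4 | step 9 | 3-({5,7-bis[(tert-butyldimethylsilyl)oxy]-2,2-dimethyl-8-[(2S)-2-methylbutanoyl]-2H-chromen-6-yl}methyl)-6-ethyl-4-hydroxy-5-methyl-2H-pyran-2-one | CCc1oc(=O)c(Cc2c(O[Si](C)(C)C(C)(C)C)c(C(=O)[C@@H](C)CC)c3OC(C)(C)C=Cc3c2O[Si](C)(C)C(C)(C)C)c(O)c1C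
F5 | step 5 | {2,6-bis[(tert-butyldimethylsilyl)oxy]-4-[(2-methylbut-3-yn-2-yl)oxy]phenyl}methanol | OCc1c(O[Si](C)(C)C(C)(C)C)cc(OC(C)(C)C#C)cc1O[Si](C)(C)C(C)(C)C
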